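Morinin L has no stereocentre, so three alkene geometries (Z, Z, E) are the whole stereochemical problem. The route rests on cutting the bond between the α-carbon C2 of the central (Z)-2-(acyloxymethyl)but-2-enoate and its ester carbonyl carbon C1, which is recognised as carbon monoxide. One palladium-catalysed three-component alkoxycarbonylation joins an alkenyl iodide (angelate already in place), CO and (E)-3,4-dimethoxycinnamyl alcohol. It forms C2–C1 and C1–O together, with retention. It exploits the contra-thermodynamic C2=C3 alkene, whose C4 methyl lies cis to C1. That site is exactly where α-iodination of (E)-crotonaldehyde places iodine. The dimethoxybenzene ring and its E-propenyl chain stay spectators.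

Key step: step 5

Remark: the target is achiral, so "single enantiomer" is read as the single Z,Z,E geometric isomer drawn.

Step 1
Reactants: 1 (E)-crotonaldehyde
Product: 2 (Z)-2-iodobut-2-enal
Conditions: I2, K2CO3, DMAP (cat.), THF/H2O, rt, dark
Reagents that add atoms: iodine, II
Why: In this nucleophile-catalysed (Baylis–Hillman-type) α-iodination, DMAP adds conjugately, the enolate is iodinated, and E1cB loss of DMAP should give the more stable enal with CHO trans to CH3, which is the Z-iodide with iodine cis to the methyl group.

Step 2
Reactants: 2 (Z)-2-iodobut-2-enal
Product: 3 (Z)-2-iodobut-2-en-1-ol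
Conditions: NaBH4, MeOH, 0 °C
Reagents that add atoms: none
Why: Chemoselective borohydride 1,2-reduction of the aldehyde should leave the C–I bond and the alkene geometry untouched.

Step 3
Reactants: 3 (Z)-2-iodobut-2-en-1-ol; 4 angelic acid
Product: 6 (Z)-2-iodobut-2-en-1-yl angelate, via alkoxyphosphonium angelate 5 (not isolated)
Conditions: PPh3, DIAD, THF, 0 °C to rt
Reagents that add atoms: none
Why: In this Mitsunobu esterification the carboxylate of 4 displaces the primary allylic oxyphosphonium group of 5 by SN2, so the acyl carbon of angelic acid is never activated and the angelate-to-tiglate isomerisation typical of acyl activation should be avoided.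

Step 4
Reactants: 7 methyl (E)-3,4-dimethoxycinnamate
Product: 8 (E)-3,4-dimethoxycinnamyl alcohol
Conditions: DIBAL-H (2.3 equiv), CH2Cl2, −78 to 0 °C; aq. Rochelle salt
Reagents that add atoms: none
Why: DIBAL-H 1,2-reduction of an α,β-unsaturated ester should stop at the allylic alcohol without touching the E alkene or the aryl methyl ethers.

Step 5
Reactants: 6 (Z)-2-iodobut-2-en-1-yl angelate; 8 (E)-3,4-dimethoxycinnamyl alcohol
Product: 11 Morinin L, via alkenylpalladium iodide 9 (not isolated), via acylpalladium iodide 10 (not isolated)
Conditions: Pd(OAc)2 (5 mol %), Xantphos (6 mol %), CO (1 atm), i-Pr2NEt (2 equiv), 6 (1.2 equiv), THF, 45 °C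
Reagents that add atoms: carbon monoxide, [C-]#[O+]
Why: Pd(0) inserts into the C(sp2)–I bond of 6 to give 9, migratory insertion of coordinated CO forms the bond between the alkene α-carbon and the new carbonyl carbon in 10, and base-assisted alcoholysis of 10 by 8 closes the ester C–O bond and returns Pd(0). The closest known reaction type is the Heck-type palladium-catalysed alkoxycarbonylation (carbonylative esterification) of alkenyl iodides, run here as a three-component union with a near-stoichiometric alcohol. No ring is closed and no stereocentre is created; the one stereo-element at stake, the Z geometry of the central C2=C3 bond, is carried over from 6 because oxidative addition and migratory insertion both proceed with retention at the sp2 carbon. The step needs chemoselectivity of Pd(0) for the C–I bond over the allylic C–O bonds of the angelate and of the newly formed cinnamyl ester, which is secured by the much faster oxidative addition of the iodide, by keeping 6 in slight excess so that Pd(0) always meets iodide, by the π-acidic CO atmosphere, by the mild temperature and by a non-nucleophilic base that cannot add SN2′ to the 2-(acyloxymethyl)enoate. CO insertion must also outrun 5-exo Heck closure of 9 onto the angelate alkene, which is held back by the s-trans (Z) ester conformation and by the trisubstituted, electron-poor acceptor.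

Compound list
1 | (E)-crotonaldehyde, (E)-but-2-enal | C/C=C/C=O | starting material
2 | (Z)-2-iodobut-2-enal (I cis to CH3) | C/C=C(\I)C=O | intermediate
3 | (Z)-2-iodobut-2-en-1-ol | C/C=C(\I)CO | intermediate
4 | angelic acid, (Z)-2-methylbut-2-enoic acid | C/C=C(/C)C(=O)O | starting material
5 | alkoxyphosphonium angelate, {[(Z)-2-iodobut-2-en-1-yl]oxy}triphenylphosphonium (Z)-2-methylbut-2-enoate | C/C=C(\I)CO[P+](c1ccccc1)(c1ccccc1)c1ccccc1.C/C=C(/C)C(=O)[O-] | intermediate
6 | (Z)-2-iodobut-2-en-1-yl angelate, (Z)-2-iodobut-2-en-1-yl (Z)-2-methylbut-2-enoate | C/C=C(/C)C(=O)OC/C(I)=C/C | intermediate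
7 | methyl (E)-3,4-dimethoxycinnamate | COC(=O)/C=C/c1ccc(OC)c(OC)c1 | starting material
8 | (E)-3,4-dimethoxycinnamyl alcohol, (E)-3-(3,4-dimethoxyphenyl)prop-2-en-1-ol | OC/C=C/c1ccc(OC)c(OC)c1 | intermediate
9 | alkenylpalladium iodide from oxidative addition of 6 (Xantphos on Pd not drawn) | C/C=C(/C)C(=O)OC/C([Pd]I)=C/C | intermediate
10 | acylpalladium iodide from CO insertion into 9 (Xantphos on Pd not drawn) | C/C=C(/C)C(=O)OC/C(=C/C)C(=O)[Pd]I | intermediate
11 | Morinin L, (E)-3-(3,4-dimethoxyphenyl)prop-2-en-1-yl (Z)-2-({[(Z)-2-methylbut-2-enoyl]oxy}methyl)but-2-enoate | C/C=C(/C)C(=O)OC/C(=C/C)C(=O)OC/C=C/c1ccc(OC)c(OC)c1 | target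

Total step count: 5
Longest linear sequence: 4 (steps 1, 2, 3, 5)

Steps most likely to fail

Step 5.
- Risk: capture of the acylpalladium species by roughly one equivalent of an allylic alcohol may be slow. That leaves time for drift of the Z geometry at the acyl stage and for β-hydride loss from a palladium alkoxide. Pd(0) may also ionise the electron-rich cinnamyl ester or the allylic angelate once the iodide runs low, which would scramble the ester groups.
- Fallback: it sets out from 6 and divides the union into a C–C and a separate C–O event. Hydroxycarbonylation of 6 (PdCl2(PPh3)2 cat., CO 1 atm, excess H2O, i-Pr2NEt, THF, rt to 40 °C; acidic work-up) has water in large excess to trap the acylpalladium species quickly. It should give (Z)-2-({[(Z)-2-methylbut-2-enoyl]oxy}methyl)but-2-enoic acid F1. Mitsunobu coupling of this acid with 8 (PPh3, DIAD, THF, 0 °C) then forms the cinnamyl C–O bond without acyl activation. The cinnamyl ester never meets palladium. The fallback comes back to the route at 11.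

Step 3.
- Risk: the angelate geometry may erode through reversible conjugate addition of phosphine or hydrazide anion. The carboxylate may attack SN2′, and removal of the phosphine-derived by-products from a small non-polar ester may be laborious.
- Fallback: it sets out from 4 and uses acyl transfer instead of O-alkylation. Treatment of 4 with 2,4,6-trichlorobenzoyl chloride and Et3N in toluene at rt should give the Yamaguchi-type mixed anhydride, angelic 2,4,6-trichlorobenzoic anhydride F2. Heating it with 3 in toluene at about 80 °C without DMAP should transfer the less hindered angeloyl group with its geometry intact. The fallback comes back to the route at 6.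

Step 1.
- Risk: crotonaldehyde may self-condense or polymerise in the basic aqueous medium. The iodination may stall, and the volatile, light-sensitive product may be lost on isolation.
- Fallback: it sets out from 1 and replaces nucleophile-catalysed α-halogenation by addition–elimination.
  - Anti addition of Br2 (CH2Cl2, 0 °C) should give racemic (2R,3S)-2,3-dibromobutanal F3.
  - Dehydrobromination with Et3N should give the more stable (Z)-2-bromobut-2-enal F4.
  - NaBH4 in MeOH at 0 °C should give (Z)-2-bromobut-2-en-1-ol F5.
  - A copper-catalysed alkenyl Finkelstein exchange (CuI cat., trans-N,N′-dimethylcyclohexane-1,2-diamine, NaI, dioxane, 110 °C) proceeds with retention and comes back to the route at 3.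

Further compounds
F1 | step 5 | (Z)-2-({[(Z)-2-methylbut-2-enoyl]oxy}methyl)but-2-enoic acid | C/C=C(/C)C(=O)OC/C(=C/C)C(=O)O
F2 | step 3 | angelic 2,4,6-trichlorobenzoic anhydride | C/C=C(/C)C(=O)OC(=O)c1c(Cl)cc(Cl)cc1Cl
F3 | step 1 | rac-(2R,3S)-2,3-dibromobutanal (one enantiomer drawn) | C[C@H](Br)[C@H](Br)C=O
F4 | step 1 | (Z)-2-bromobut-2-enal | C/C=C(\Br)C=O
F5 | step 1 | (Z)-2-bromobut-2-en-1-ol | C/C=C(\Br)CO
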